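The route rests on cutting C3–C4 (plakortolide numbering, C1 = lactone C=O). This is the fusion bond shared by the 1,2-dioxane and the γ-lactone, and it joins the two oxygen-bearing carbons. A γ-lactone with a β-oxygen at C3 and a quaternary C4 is the Baeyer–Villiger product of a 3-alkoxy-2,2-dialkylcyclobutanone, hence of a dialkylketene and a vinyl ether. The key step is an intramolecular [2+2] cycloaddition of ketene 8, whose vinyl ether hangs on a sacrificial (R)-carbinol carbon (the future C6). It forms C3–C4 and C1–C2 together, closes two rings and fixes C4. Ring expansion, retro-oxa-Michael opening, insertion of H2O2 and an axial allylation of the C6 peroxycarbenium ion complete the target.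

Key step: step 4

Remark: the discussion uses C1 (lactone C=O), C2 (CH2), C3 (CH–OO), C4 (C(CH3)–O-acyl), C5 (CH2), C6 (C(CH3)(chain)–OO) and C7 onward for the side chain; systematic names use their own ring numbering.

Step 1
Reactants: 1 propionitrile; 2 (R)-propylene oxide
Product: 3 (4R)-4-hydroxy-2-methylpentanenitrile (both C2 epimers)
Conditions: LDA (1.1 equiv), THF, −78 °C; then 2, −78 °C to rt; H2O
Reagents that add atoms: none
Why: SN2 opening of the epoxide at its CH2 carbon by the lithiated nitrile (nitrile-anion alkylation) leaves the (R)-carbinol centre untouched, and the epimeric centre next to the nitrile is irrelevant because it becomes the sp2 ketene carbon in step 4.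

Step 2
Reactants: 3 (4R)-4-hydroxy-2-methylpentanenitrile; 4 butyl vinyl ether
Product: 5 (4R)-4-(ethenyloxy)-2-methylpentanenitrile
Conditions: Pd(OCOCF3)2 (1 mol%), 4,7-diphenyl-1,10-phenanthroline (1 mol%), Et3N (5 mol%), 4 as solvent, 75 °C
Reagents that add atoms: none
Why: Palladium-catalysed transfer vinylation (transetherification) moves the vinyl group onto the alcohol oxygen under nearly neutral conditions without touching the C–O bond of the stereocentre, and the excess of 4 drives the equilibrium.

Step 3
Reactants: 5 (4R)-4-(ethenyloxy)-2-methylpentanenitrile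
Product: 6 (4R)-4-(ethenyloxy)-2-methylpentanoic acid
Conditions: KOH, ethylene glycol/H2O, 130 °C; then cold 1 M HCl to pH 5, Et2O extraction, used at once
Reagents that add atoms: potassium hydroxide, [K+].[OH-]; water, O
Why: In this alkaline nitrile hydrolysis the vinyl ether is inert to hydroxide, so only the short, cold acidification has to be kept mild.

Step 4
Reactants: 6 (4R)-4-(ethenyloxy)-2-methylpentanoic acid
Product: 9 (1R,3R,5R)-3,5-dimethyl-2-oxabicyclo[3.2.0]heptan-6-one, via acid chloride 7 (not isolated), via ketene 8 (not isolated)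
Conditions: 1-chloro-N,N,2-trimethylprop-1-en-1-amine, CH2Cl2, 0 °C; then slow addition to Et3N, toluene, reflux, high dilution
Reagents that add atoms: none
Why: Dehydrochlorination of 7 gives ketene 8, whose electrophilic carbon C1 is attacked by the nucleophilic terminal carbon C2 of the vinyl ether while the ketene carbon C4 bonds to the oxygen-bearing carbon C3, in an asynchronous thermal [2+2] cycloaddition. The closest known reaction type is the intramolecular ketene–alkene cycloaddition, and dialkylketenes with alkyl vinyl ethers are known to give 3-alkoxy-2,2-dialkylcyclobutanones. The four-membered ring closes as the [2+2] adduct, and the five-membered oxacycle (C3, C4, C5, C6, O) closes with it because the three-atom tether C5–C6–O links the two π systems in the fused mode that gives bicyclo[3.2.0]heptanones. The fused rather than bridged regiochemistry is secured twice, by the oxygen on C3, which stabilises the developing positive charge there, and by the tether length. C3 and C4 can only be cis-fused, and their absolute sense is set by the C6 stereocentre, whose methyl group should take the convex face of the folding bicycle (the side of C4–CH3 and C3–H), away from the ketene carbonyl. The concave-methyl diastereomer is removed by chromatography, so the configurational purity at C4 does not rest on the selectivity alone, and slow addition at high dilution suppresses ketene dimerisation.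

Step 5
Reactants: 9 (1R,3R,5R)-3,5-dimethyl-2-oxabicyclo[3.2.0]heptan-6-one
Product: 10 (3aR,5R,6aR)-5,6a-dimethyltetrahydrofuro[3,2-b]furan-2(3H)-one
Conditions: mCPBA, CH2Cl2, 0 °C to rt
Reagents that add atoms: mCPBA, O=C(OO)c1cccc(Cl)c1
Why: In this Baeyer–Villiger oxidation, driven by release of cyclobutanone strain, the quaternary carbon C4 migrates in preference to the CH2 group C2 and does so with retention, which turns C4–C1 into the C4–O–C1 lactone linkage.

Step 6
Reactants: 10 (3aR,5R,6aR)-5,6a-dimethyltetrahydrofuro[3,2-b]furan-2(3H)-one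
Product: 12 (5R)-5-methyl-5-(2-oxopropyl)furan-2(5H)-one, via lithium alkoxide 11 (not isolated)
Conditions: LiHMDS (1.05 equiv), THF, −78 to −40 °C; then PhS(Cl)=N-t-Bu, −78 °C
Reagents that add atoms: none
Why: Deprotonation at C2 triggers E1cB retro-oxa-Michael cleavage of the C3–O bond, and the resulting alkoxide 11 is oxidised in the same flask by the Mukaiyama oxidation before it can re-add; C4 is untouched, while the relay centre C6 and C3 are erased on purpose.

Step 7
Reactants: 12 (5R)-5-methyl-5-(2-oxopropyl)furan-2(5H)-one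
Product: 14 (4aR,7aR)-3-methoxy-3,4a-dimethyltetrahydro-3H-furo[3,2-c][1,2]dioxin-6(4H)-one (both epimers at the ketal carbon C6), via methoxy hydroperoxide 13 (not isolated)
Conditions: urea·H2O2, Sc(OTf)3 (cat.), MeOH, rt; then Et2NH (cat.), MeOH, rt
Reagents that add atoms: hydrogen peroxide (as its urea adduct), OO; methanol, CO
Why: Acid-catalysed peroxyketalisation of the ketone gives 13, and a 6-exo-trig oxa-Michael addition of its OOH group to the butenolide closes the 1,2-dioxane; the tether on C4 reaches only the face of C3 that gives the cis-fused bicycle, so C3 becomes (R).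

Step 8
Reactants: 14 (4aR,7aR)-3-methoxy-3,4a-dimethyltetrahydro-3H-furo[3,2-c][1,2]dioxin-6(4H)-one; 15 allyltrimethylsilane
Product: 16 (3S,4aR,7aR)-3,4a-dimethyl-3-(prop-2-en-1-yl)tetrahydro-3H-furo[3,2-c][1,2]dioxin-6(4H)-one
Conditions: 15 (3 equiv), TMSOTf (0.3 equiv), CH2Cl2, −78 °C
Reagents that add atoms: none
Why: This is a Hosomi–Sakurai-type allylation of a peroxycarbenium ion: both ketal epimers ionise to one C6=O+ half-chair with C4–CH3 and C3–CH2 pseudoequatorial and the C4 acyloxy oxygen pseudoaxial, and axial attack leading directly to the chair should place the allyl group cis to the lactone oxygen, which is the (6S) configuration.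

Step 9
Reactants: 17 phenylmagnesium bromide; 18 11-bromoundec-1-ene
Product: 19 11-phenylundec-1-ene
Conditions: Li2CuCl4 (3 mol%), THF, 0 °C to rt
Reagents that add atoms: none
Why: Copper-catalysed Grignard–alkyl halide cross-coupling displaces the primary bromide and leaves the terminal alkene untouched.

Step 10
Reactants: 16 (3S,4aR,7aR)-3,4a-dimethyl-3-(prop-2-en-1-yl)tetrahydro-3H-furo[3,2-c][1,2]dioxin-6(4H)-one; 19 11-phenylundec-1-ene
Product: 20 (3S,4aR,7aR)-3,4a-dimethyl-3-[(2E)-12-phenyldodec-2-en-1-yl]tetrahydro-3H-furo[3,2-c][1,2]dioxin-6(4H)-one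
Conditions: 19 (3 equiv), second-generation Hoveyda–Grubbs catalyst (5 mol%), CH2Cl2, 40 °C
Reagents that add atoms: none
Why: This is an olefin cross-metathesis of two unhindered terminal alkenes with the cheap partner in excess; the ruthenium carbene tolerates hindered dialkyl peroxides and lactones, and the alkene geometry is irrelevant because the alkene is reduced next.

Step 11
Reactants: 20 (3S,4aR,7aR)-3,4a-dimethyl-3-[(2E)-12-phenyldodec-2-en-1-yl]tetrahydro-3H-furo[3,2-c][1,2]dioxin-6(4H)-one
Product: 21 plakortolide K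
Conditions: 2-nitrobenzenesulfonylhydrazide (excess, in portions), THF, rt
Reagents that add atoms: none
Why: Diimide reduction transfers H2 to the C=C bond in a concerted way and, unlike catalytic hydrogenation, leaves the O–O bond and all three stereocentres untouched.

Compound list
1 | propionitrile | CCC#N | starting material
2 | (R)-propylene oxide | C[C@@H]1CO1 | starting material
3 | (4R)-4-hydroxy-2-methylpentanenitrile (C2 epimers) | C[C@@H](O)CC(C)C#N | intermediate
4 | butyl vinyl ether | C=COCCCC | starting material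
5 | (4R)-4-(ethenyloxy)-2-methylpentanenitrile | C[C@@H](OC=C)CC(C)C#N | intermediate
6 | (4R)-4-(ethenyloxy)-2-methylpentanoic acid | C[C@@H](OC=C)CC(C)C(=O)O | intermediate
7 | (4R)-4-(ethenyloxy)-2-methylpentanoyl chloride | C[C@@H](OC=C)CC(C)C(=O)Cl | intermediate
8 | (4R)-4-(ethenyloxy)-2-methylpent-1-en-1-one (ketene) | C[C@@H](OC=C)CC(C)=C=O | intermediate
9 | (1R,3R,5R)-3,5-dimethyl-2-oxabicyclo[3.2.0]heptan-6-one | C[C@@H]1C[C@@]2(C)C(=O)C[C@H]2O1 | intermediate
10 | (3aR,5R,6aR)-5,6a-dimethyltetrahydrofuro[3,2-b]furan-2(3H)-one | C[C@@H]1C[C@@]2(C)OC(=O)C[C@H]2O1 | intermediate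
11 | lithium (2R)-1-[(2R)-2-methyl-5-oxo-2,5-dihydrofuran-2-yl]propan-2-olate | C[C@@H]([O-])C[C@@]1(C)OC(=O)C=C1.[Li+] | intermediate
12 | (5R)-5-methyl-5-(2-oxopropyl)furan-2(5H)-one | CC(=O)C[C@@]1(C)OC(=O)C=C1 | intermediate
13 | (5R)-5-(2-hydroperoxy-2-methoxypropyl)-5-methylfuran-2(5H)-one | COC(C)(OO)C[C@@]1(C)OC(=O)C=C1 | intermediate
14 | (4aR,7aR)-3-methoxy-3,4a-dimethyltetrahydro-3H-furo[3,2-c][1,2]dioxin-6(4H)-one (ketal epimers) | COC1(C)C[C@@]2(C)OC(=O)C[C@H]2OO1 | intermediate
15 | allyltrimethylsilane | C=CC[Si](C)(C)C | starting material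
16 | (3S,4aR,7aR)-3,4a-dimethyl-3-(prop-2-en-1-yl)tetrahydro-3H-furo[3,2-c][1,2]dioxin-6(4H)-one | C[C@]1(CC=C)C[C@@]2(C)OC(=O)C[C@H]2OO1 | intermediate
17 | phenylmagnesium bromide | Br[Mg]c1ccccc1 | starting material
18 | 11-bromoundec-1-ene | C=CCCCCCCCCCBr | starting material
19 | 11-phenylundec-1-ene | C=CCCCCCCCCCc1ccccc1 | intermediate
20 | (3S,4aR,7aR)-3,4a-dimethyl-3-[(2E)-12-phenyldodec-2-en-1-yl]tetrahydro-3H-furo[3,2-c][1,2]dioxin-6(4H)-one | C[C@]1(C/C=C/CCCCCCCCCc2ccccc2)C[C@@]2(C)OC(=O)C[C@H]2OO1 | intermediate
21 | plakortolide K, (3S,4aR,7aR)-3,4a-dimethyl-3-(12-phenyldodecyl)tetrahydro-3H-furo[3,2-c][1,2]dioxin-6(4H)-one | C[C@]1(CCCCCCCCCCCCc2ccccc2)C[C@@]2(C)OC(=O)C[C@H]2OO1 | target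

Total step count: 11. Longest linear sequence: 10 steps (steps 1 to 8, 10 and 11).

Steps most likely to fail

Step 4. The ketene may dimerise faster than it cyclises, or the C6 methyl group may discriminate poorly between the two faces. If the sense of induction proves opposite, the enantiomeric epoxide in step 1 corrects it. The fallback sets out from 6 and comes back at 9. Acid chloride 7 is intercepted with pyrrolidine to give the amide 1-[(4R)-4-(ethenyloxy)-2-methylpentanoyl]pyrrolidine F1. Tf2O and 2,6-di-tert-butyl-4-methylpyridine in CH2Cl2 convert it into the keteniminium triflate F2, a much stronger electrophile that does not dimerise. F2 undergoes the intramolecular keteniminium–alkene [2+2] cycloaddition at or below room temperature to the cyclobutaniminium triflate F3, and aqueous NaHCO3 hydrolyses F3 to 9.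

Step 6. The ring-opened alkoxide may re-add to the butenolide before it is oxidised, or residual base may expel the lactone carboxylate from the β-acyloxy ketone product. The fallback sets out from 10 and comes back at 12, replacing the anionic opening by C–H oxidation. Methyl(trifluoromethyl)dioxirane hydroxylates the tertiary C6–H bond, the most electron-rich C–H bond next to an ether oxygen. This gives the cyclic hemiketal (3aR,6aR)-5-hydroxy-5,6a-dimethyltetrahydrofuro[3,2-b]furan-2(3H)-one F4, the ring tautomer of (4R,5R)-4-hydroxy-5-methyl-5-(2-oxopropyl)dihydrofuran-2(3H)-one F5. MsCl/Et3N at −20 °C traps the open form as its mesylate F6, which loses methanesulfonate by E1cB elimination to give 12.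

Step 8. The Lewis acid may provoke heterolytic O–O cleavage of the peroxyketal, or attack on the peroxycarbenium ion may be poorly face-selective. The fallback sets out from 12 and comes back at 21. It uses known cobalt chemistry and gives up control at C6.
- Reagent 17 is coupled with 1,12-dibromododecane (Li2CuCl4) to give (12-bromododecyl)benzene F7.
- Its Grignard reagent 12-phenyldodecylmagnesium bromide F8, in the presence of CeCl3 at −78 °C, adds to the ketone of 12 to give the tertiary alcohol F9.
- The Burgess reagent dehydrates F9 to the 1,1-disubstituted alkene F10. Its double-bond isomers lead to the same C6 radical.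
- Mukaiyama–Isayama hydroperoxysilylation (Co(thd)2, thd = 2,2,6,6-tetramethylheptane-3,5-dionate, O2, Et3SiH) gives the triethylsilyl peroxide F11.
- Bu4NF frees the hydroperoxide F12, which closes by the oxa-Michael addition of step 7 to 21 and its C6 epimer F13. The two are separated by chromatography.

Further compounds
F1 | step 4 | 1-[(4R)-4-(ethenyloxy)-2-methylpentanoyl]pyrrolidine | C[C@@H](OC=C)CC(C)C(=O)N1CCCC1
F2 | step 4 | 1-[(4R)-4-(ethenyloxy)-2-methylpent-1-en-1-ylidene]pyrrolidinium triflate (keteniminium salt) | C[C@@H](OC=C)CC(C)=C=[N+]1CCCC1.[O-]S(=O)(=O)C(F)(F)F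
F3 | step 4 | 1-[(1R,3R,5S)-3,5-dimethyl-2-oxabicyclo[3.2.0]heptan-6-ylidene]pyrrolidinium triflate | C[C@@H]1C[C@@]2(C)C(=[N+]3CCCC3)C[C@H]2O1.[O-]S(=O)(=O)C(F)(F)F
F4 | step 6 | (3aR,6aR)-5-hydroxy-5,6a-dimethyltetrahydrofuro[3,2-b]furan-2(3H)-one | CC1(O)C[C@@]2(C)OC(=O)C[C@H]2O1
F5 | step 6 | (4R,5R)-4-hydroxy-5-methyl-5-(2-oxopropyl)dihydrofuran-2(3H)-one | CC(=O)C[C@@]1(C)OC(=O)C[C@H]1O
F6 | step 6 | (2R,3R)-2-methyl-5-oxo-2-(2-oxopropyl)tetrahydrofuran-3-yl methanesulfonate | CC(=O)C[C@@]1(C)OC(=O)C[C@H]1OS(C)(=O)=O
F7 | step 8 | (12-bromododecyl)benzene | BrCCCCCCCCCCCCc1ccccc1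
F8 | step 8 | 12-phenyldodecylmagnesium bromide | Br[Mg]CCCCCCCCCCCCc1ccccc1
F9 | step 8 | (5R)-5-(2-hydroxy-2-methyl-14-phenyltetradecyl)-5-methylfuran-2(5H)-one (carbinol epimers) | CC(O)(CCCCCCCCCCCCc1ccccc1)C[C@@]1(C)OC(=O)C=C1
F10 | step 8 | (5R)-5-methyl-5-(2-methylidene-14-phenyltetradecyl)furan-2(5H)-one | C=C(CCCCCCCCCCCCc1ccccc1)C[C@@]1(C)OC(=O)C=C1
F11 | step 8 | (5R)-5-methyl-5-[2-methyl-14-phenyl-2-(triethylsilylperoxy)tetradecyl]furan-2(5H)-one (C6 epimers) | CC[Si](CC)(CC)OOC(C)(CCCCCCCCCCCCc1ccccc1)C[C@@]1(C)OC(=O)C=C1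
F12 | step 8 | (5R)-5-(2-hydroperoxy-2-methyl-14-phenyltetradecyl)-5-methylfuran-2(5H)-one (C6 epimers) | CC(OO)(CCCCCCCCCCCCc1ccccc1)C[C@@]1(C)OC(=O)C=C1
F13 | step 8 | (3R,4aR,7aR)-3,4a-dimethyl-3-(12-phenyldodecyl)tetrahydro-3H-furo[3,2-c][1,2]dioxin-6(4H)-one (C6 epimer of 21) | C[C@@]1(CCCCCCCCCCCCc2ccccc2)C[C@@]2(C)OC(=O)C[C@H]2OO1
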